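**Plan**
The retrosynthesis first cuts the C7–O–C1' ether, giving scopoletin and a C10 allylic alcohol, then cuts C4'–C5' of the side chain, and finally cuts the coumarin at O1–C2, C5–C6, C4a–C8a and C8–C8a.
The enabling feature is on the benzene ring: the C6 methoxy group is para to the oxygen-bearing C8a, the C7 oxygen sits next to C6, and C3=C4 of the pyranone ring is cis. This is the 4-methoxyphenol pattern that a methoxycarbene, an alkyne and CO assemble.
Forward, the benzene ring and then the pyranone ring form in one flask from an open-chain chromium carbene complex and a Z enynoate, and acid then frees the C7 phenol.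
The side chain is built by adding a C5 dialkylzinc to a commercial E C5 enal ester, and it is joined to the phenol by Mitsunobu etherification before fluoride removes the silyl groups.
The only stereocentre, C4' (R), is set by the chiral ligand in the dialkylzinc addition; the E alkene is bought in and never touched.

Key step: step 5

Remark: 11 is drawn as the metal-free phenol; in the flask it should stay π-bound to a Cr(CO)3 fragment until air is admitted, and lactonisation may occur before or after that point.

**Step 1**
Reactants: 1 tert-butyl vinyl ether; 2 chromium hexacarbonyl, Cr(CO)6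
Product: 5 pentacarbonyl[(1-tert-butoxyvinyl)(methoxy)carbene]chromium, via 1-tert-butoxyvinyllithium 3 (not isolated), via lithium acylchromate 4 (not isolated)
Conditions: t-BuLi, THF, −78 → 0 °C; Cr(CO)6, THF, 0 °C → rt; then Me3OBF4, CH2Cl2, 0 °C
Reagents that add atoms: trimethyloxonium tetrafluoroborate, C[O+](C)C.F[B-](F)(F)F
Why: α-Lithiation of an alkyl vinyl ether by t-BuLi followed by the Fischer carbene synthesis (addition of the vinyllithium to a CO ligand of zerovalent chromium, then O-methylation of the acylchromate by the oxonium salt) is the standard entry to alkenyl(methoxy)carbene complexes, and the α-oxygen of the vinyl group is only a spectator.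

**Step 2**
Reactants: 6 methyl propiolate
Product: 7 methyl (Z)-3-iodoacrylate
Conditions: NaI, AcOH, 70 °C
Reagents that add atoms: sodium iodide, [Na+].[I-]
Why: Hydroiodination of the ynoate by conjugate addition of iodide and anti protonation should give the kinetic Z iodoacrylate, which does not isomerise at 70 °C.

**Step 3**
Reactants: 7 methyl (Z)-3-iodoacrylate; 8 trimethylsilylacetylene
Product: 9 methyl (Z)-5-(trimethylsilyl)pent-2-en-4-ynoate
Conditions: Pd(PPh3)2Cl2 (2 mol %), CuI (4 mol %), Et3N, THF, 0 °C → rt
Reagents that add atoms: none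
Why: Sonogashira coupling of a vinyl iodide is stereospecific at palladium (oxidative addition and reductive elimination with retention), so the Z geometry should be carried over at this low temperature.

**Step 4**
Reactants: 9 methyl (Z)-5-(trimethylsilyl)pent-2-en-4-ynoate
Product: 10 methyl (Z)-pent-2-en-4-ynoate
Conditions: Bu4NF, AcOH, THF, −20 → 0 °C
Reagents that add atoms: none
Why: Fluoride-induced protodesilylation of the alkynylsilane, buffered with acetic acid so that no free alkoxide or acetylide can add to or isomerise the Z enynoate; the volatile product is best carried on as a THF solution.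

**Step 5**
Reactants: 5 pentacarbonyl[(1-tert-butoxyvinyl)(methoxy)carbene]chromium; 10 methyl (Z)-pent-2-en-4-ynoate
Product: 12 7-tert-butoxy-6-methoxycoumarin, via hydroxycinnamate ester 11 (not isolated)
Conditions: THF (0.05 M), 55 °C, Ar, slight excess of 10; then air, rt
Reagents that add atoms: none
Why: Loss of one CO from zerovalent chromium in 5 opens a site for the alkyne of 10, which inserts with its terminal CH bonded to the carbene carbon (C5–C6); CO insertion into the resulting vinylcarbene (C4a–C8a) gives a chromium-bound dienylketene that closes onto the vinyl CH2 (C8–C8a), and tautomerisation gives the 4-methoxyphenol 11. The closest known reaction is the Dötz benzannulation of alkenyl(methoxy)carbene chromium complexes with terminal alkynes and conjugated enynes, including complexes whose alkenyl unit carries an α-alkoxy group. The benzene ring closes by 6π-electrocyclisation in a formal [3+2+1] assembly, and the pyranone ring closes by 6-exo-trig attack of the new phenol oxygen on the cis-placed methyl ester (O1–C2) with loss of methanol, as (Z)-2-hydroxycinnamates do readily. No stereocentre is formed. The step needs regioselective insertion, which a terminal alkyne secures by placing its only substituent next to the CO-derived carbon for steric reasons, and it needs the Z alkene, which is fixed in 10 beforehand. It also needs CO insertion to outrun capture of the vinylcarbene by the ester carbonyl, which the weak donor ability of an ester oxygen, the methoxy group on the carbene and THF as solvent should favour; air rather than a ceric oxidant then frees the electron-rich arene from chromium.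

**Step 6**
Reactants: 12 7-tert-butoxy-6-methoxycoumarin
Product: 13 scopoletin (7-hydroxy-6-methoxycoumarin)
Conditions: CF3CO2H, CH2Cl2, 0 °C → rt
Reagents that add atoms: none
Why: Acidolysis of the aryl tert-butyl ether (loss of the tert-butyl cation as isobutene) should leave the methyl ether and the lactone untouched.

**Step 7**
Reactants: 14 2-methylbut-3-en-2-ol
Product: 15 triethyl[(2-methylbut-3-en-2-yl)oxy]silane
Conditions: Et3SiOTf, 2,6-lutidine, CH2Cl2, −78 → 0 °C
Reagents that add atoms: triethylsilyl trifluoromethanesulfonate, CC[Si](CC)(CC)OS(=O)(=O)C(F)(F)F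
Why: Silylation with a silyl triflate and a hindered pyridine base is the standard way to protect a tertiary alcohol.

**Step 8**
Reactants: 15 triethyl[(2-methylbut-3-en-2-yl)oxy]silane; 16 ethyl (E)-3-methyl-4-oxobut-2-enoate
Product: 19 ethyl (R,E)-4-hydroxy-3,7-dimethyl-7-(triethylsilyloxy)oct-2-enoate, via alkyldiethylborane 17 (not isolated), via dialkylzinc 18 (not isolated)
Conditions: Et2BH (from BH3·SMe2 + Et3B), 0 °C → rt; Et2Zn, 0 °C, then volatiles removed in vacuo; 16, Ti(OiPr)4, (1S,2S)-N,N'-(cyclohexane-1,2-diyl)bis(trifluoromethanesulfonamide) (8 mol %), toluene, −20 °C; H2O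
Reagents that add atoms: none
Why: Hydroboration puts boron on the unhindered terminal carbon, boron–zinc exchange gives the functionalised dialkylzinc, and its titanium bis-sulfonamide-catalysed asymmetric 1,2-addition to the α-substituted enal creates C4; the (1S,2S) ligand is chosen because its (1R,2R) antipode is known to deliver alkyl groups to the Si face of aryl and alkenyl aldehydes, so Re-face attack here should give the R carbinol (to be confirmed by MTPA ester analysis), while the ester is inert to the zinc reagent at −20 °C.

**Step 9**
Reactants: 19 ethyl (R,E)-4-hydroxy-3,7-dimethyl-7-(triethylsilyloxy)oct-2-enoate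
Product: 20 ethyl (R,E)-3,7-dimethyl-4,7-bis(triethylsilyloxy)oct-2-enoate
Conditions: Et3SiOTf, 2,6-lutidine, CH2Cl2, −78 °C
Reagents that add atoms: triethylsilyl trifluoromethanesulfonate, CC[Si](CC)(CC)OS(=O)(=O)C(F)(F)F
Why: O-Silylation of the secondary allylic alcohol does not break the C4–O bond, so the configuration should be retained.

**Step 10**
Reactants: 20 ethyl (R,E)-3,7-dimethyl-4,7-bis(triethylsilyloxy)oct-2-enoate
Product: 21 (R,E)-3,7-dimethyl-4,7-bis(triethylsilyloxy)oct-2-en-1-ol
Conditions: i-Bu2AlH, CH2Cl2, −78 °C; aq. potassium sodium tartrate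
Reagents that add atoms: none
Why: i-Bu2AlH reduces an α,β-unsaturated ester by 1,2-hydride addition to the primary allylic alcohol at −78 °C without affecting silyl ethers or alkene geometry.

**Step 11**
Reactants: 13 scopoletin; 21 (R,E)-3,7-dimethyl-4,7-bis(triethylsilyloxy)oct-2-en-1-ol
Product: 22 7-{[(R,E)-3,7-dimethyl-4,7-bis(triethylsilyloxy)oct-2-en-1-yl]oxy}-6-methoxycoumarin
Conditions: PPh3, DIAD, THF, 0 °C → rt
Reagents that add atoms: none
Why: In this Mitsunobu etherification the phenol (pKa about 9) protonates the betaine and its phenoxide displaces the alkoxyphosphonium at the primary allylic carbon by SN2, leaving the alkene geometry and the C4' stereocentre untouched.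

**Step 12**
Reactants: 22 7-{[(R,E)-3,7-dimethyl-4,7-bis(triethylsilyloxy)oct-2-en-1-yl]oxy}-6-methoxycoumarin
Product: 23 7-{[(R,E)-4,7-dihydroxy-3,7-dimethyloct-2-en-1-yl]oxy}-6-methoxycoumarin (CNP0197418.1)
Conditions: HF·pyridine, pyridine, THF, 0 °C → rt
Reagents that add atoms: none
Why: Fluoride cleaves both triethylsilyl ethers through the strong Si–F bond, and buffering with pyridine should prevent acid-promoted ionisation of the allylic alcohol and keep the lactone closed.

**Compound list**
1 | tert-butyl vinyl ether | C=COC(C)(C)C | starting material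
2 | chromium hexacarbonyl, Cr(CO)6 | O=C=[Cr](=C=O)(=C=O)(=C=O)(=C=O)=C=O | starting material
3 | 1-tert-butoxyvinyllithium | [Li]C(=C)OC(C)(C)C | intermediate
4 | lithium pentacarbonyl(2-tert-butoxy-1-oxidoprop-2-en-1-ylidene)chromate (lithium acylchromate) | [Li+].[O-]C(C(=C)OC(C)(C)C)=[Cr](=C=O)(=C=O)(=C=O)(=C=O)=C=O | intermediate
5 | pentacarbonyl[(1-tert-butoxyvinyl)(methoxy)carbene]chromium | COC(C(=C)OC(C)(C)C)=[Cr](=C=O)(=C=O)(=C=O)(=C=O)=C=O | intermediate
6 | methyl propiolate | C#CC(=O)OC | starting material
7 | methyl (Z)-3-iodoacrylate | COC(=O)/C=C\I | intermediate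
8 | trimethylsilylacetylene | C#C[Si](C)(C)C | starting material
9 | methyl (Z)-5-(trimethylsilyl)pent-2-en-4-ynoate | COC(=O)/C=C\C#C[Si](C)(C)C | intermediate
10 | methyl (Z)-pent-2-en-4-ynoate | COC(=O)/C=C\C#C | intermediate
11 | methyl (Z)-3-(4-tert-butoxy-2-hydroxy-5-methoxyphenyl)acrylate | COC(=O)/C=C\c1cc(OC)c(OC(C)(C)C)cc1O | intermediate
12 | 7-tert-butoxy-6-methoxycoumarin | COc1cc2ccc(=O)oc2cc1OC(C)(C)C | intermediate
13 | scopoletin (7-hydroxy-6-methoxycoumarin) | COc1cc2ccc(=O)oc2cc1O | intermediate
14 | 2-methylbut-3-en-2-ol | C=CC(C)(C)O | starting material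
15 | triethyl[(2-methylbut-3-en-2-yl)oxy]silane | C=CC(C)(C)O[Si](CC)(CC)CC | intermediate
16 | ethyl (E)-3-methyl-4-oxobut-2-enoate | CCOC(=O)/C=C(\C)C=O | starting material
17 | diethyl[3-methyl-3-(triethylsilyloxy)butyl]borane | CCB(CC)CCC(C)(C)O[Si](CC)(CC)CC | intermediate
18 | bis[3-methyl-3-(triethylsilyloxy)butyl]zinc | CC[Si](CC)(CC)OC(C)(C)CC[Zn]CCC(C)(C)O[Si](CC)(CC)CC | intermediate
19 | ethyl (R,E)-4-hydroxy-3,7-dimethyl-7-(triethylsilyloxy)oct-2-enoate | CCOC(=O)/C=C(\C)[C@H](O)CCC(C)(C)O[Si](CC)(CC)CC | intermediate
20 | ethyl (R,E)-3,7-dimethyl-4,7-bis(triethylsilyloxy)oct-2-enoate | CCOC(=O)/C=C(\C)[C@H](O[Si](CC)(CC)CC)CCC(C)(C)O[Si](CC)(CC)CC | intermediate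
21 | (R,E)-3,7-dimethyl-4,7-bis(triethylsilyloxy)oct-2-en-1-ol | OC/C=C(\C)[C@H](O[Si](CC)(CC)CC)CCC(C)(C)O[Si](CC)(CC)CC | intermediate
22 | 7-{[(R,E)-3,7-dimethyl-4,7-bis(triethylsilyloxy)oct-2-en-1-yl]oxy}-6-methoxycoumarin | COc1cc2ccc(=O)oc2cc1OC/C=C(\C)[C@H](O[Si](CC)(CC)CC)CCC(C)(C)O[Si](CC)(CC)CC | intermediate
23 | 7-{[(R,E)-4,7-dihydroxy-3,7-dimethyloct-2-en-1-yl]oxy}-6-methoxycoumarin (CNP0197418.1) | COc1cc2ccc(=O)oc2cc1OC/C=C(\C)[C@H](O)CCC(C)(C)O | target

**Step count**
Total: 12 steps. Longest linear sequence: 7 steps (steps 2, 3, 4, 5, 6, 11, 12, from methyl propiolate).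

**Steps most likely to fail**

Step 5. The vinylcarbene formed after alkyne insertion may be captured by the ester carbonyl oxygen or the enoate alkene before CO inserts, or the electron-poor enyne may oligomerise at chromium, so that little benzannulation occurs. The fallback leaves the chromium route and builds the pyranone ring on a preformed benzene ring. It sets out from methyl propiolate 6, which would be combined with commercial 4-methoxybenzene-1,3-diol (COc1ccc(O)cc1O) in a palladium-catalysed hydroarylation and lactonisation (Pd(OAc)2, NaOAc, HCO2H, rt). The new C–C bond should form at the ring position para to the 3-hydroxyl and ortho to the 1-hydroxyl, which then closes the lactone. This would give scopoletin 13 directly, where the route is rejoined; no compound outside the list is made (F0).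

Step 1. α-Deprotonation of the hindered vinyl ether may stay incomplete, so that t-BuLi itself adds to Cr(CO)6, and the electron-rich complex may decompose during O-methylation. The fallback changes the oxygen substituent and the way the C7 phenol is later freed. It sets out from 2: commercial isopropyl vinyl ether (C=COC(C)C) would be lithiated with t-BuLi to 1-isopropoxyvinyllithium F1, which adds to 2 to give the lithium acylchromate F2, and methylation with Me3OBF4 gives pentacarbonyl[(1-isopropoxyvinyl)(methoxy)carbene]chromium F3. Benzannulation of F3 with 10 under the conditions of step 5 should pass through methyl (Z)-3-(2-hydroxy-4-isopropoxy-5-methoxyphenyl)acrylate F4 to 7-isopropoxy-6-methoxycoumarin F5. BCl3 in CH2Cl2 (−78 → 0 °C) cleaves an isopropyl aryl ether selectively next to a methyl ether and would return the route at scopoletin 13.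

Step 8. Uncatalysed background addition, incomplete boron–zinc exchange or binding of the ester to titanium may erode the facial selectivity. The fallback sets the stereocentre by reduction instead of C–C bond formation. It sets out from 16 and 18: addition without the chiral ligand (Ti(OiPr)4 alone, toluene, 0 °C) would give racemic ethyl (E)-4-hydroxy-3,7-dimethyl-7-(triethylsilyloxy)oct-2-enoate F6. MnO2 in CH2Cl2 oxidises the allylic alcohol to ethyl (E)-3,7-dimethyl-4-oxo-7-(triethylsilyloxy)oct-2-enoate F7. Corey–Bakshi–Shibata reduction with (S)-2-methyl-CBS-oxazaborolidine [(3aS)-1-methyl-3,3-diphenyltetrahydro-1H,3H-pyrrolo[1,2-c][1,3,2]oxazaborole] and catecholborane (toluene, −78 °C), with the alkenyl group as the large substituent, should return the R alcohol 19.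

**Further compounds**
F0 | step 5 | none | none
F1 | step 1 | 1-isopropoxyvinyllithium | [Li]C(=C)OC(C)C
F2 | step 1 | lithium pentacarbonyl(2-isopropoxy-1-oxidoprop-2-en-1-ylidene)chromate | [Li+].[O-]C(C(=C)OC(C)C)=[Cr](=C=O)(=C=O)(=C=O)(=C=O)=C=O
F3 | step 1 | pentacarbonyl[(1-isopropoxyvinyl)(methoxy)carbene]chromium | COC(C(=C)OC(C)C)=[Cr](=C=O)(=C=O)(=C=O)(=C=O)=C=O
F4 | step 1 | methyl (Z)-3-(2-hydroxy-4-isopropoxy-5-methoxyphenyl)acrylate | COC(=O)/C=C\c1cc(OC)c(OC(C)C)cc1O
F5 | step 1 | 7-isopropoxy-6-methoxycoumarin | COc1cc2ccc(=O)oc2cc1OC(C)C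
F6 | step 8 | racemic ethyl (E)-4-hydroxy-3,7-dimethyl-7-(triethylsilyloxy)oct-2-enoate | CCOC(=O)/C=C(\C)C(O)CCC(C)(C)O[Si](CC)(CC)CC
F7 | step 8 | ethyl (E)-3,7-dimethyl-4-oxo-7-(triethylsilyloxy)oct-2-enoate | CCOC(=O)/C=C(\C)C(=O)CCC(C)(C)O[Si](CC)(CC)CC
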